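The readings are simulated from invented constants, noise included.

A small charge of E, 4.9 mM, works on 0.98 M of X, and what I want to follow is how J is shared between G and L.

common to all: X 0.98 M; E 4.9 mM

| flask | J | remark | time |
|---|---|---|---|
| autumn | 0.44 M | run made earlier |  |
| dusk | 1.8 M | run made earlier |  |
| flask | 0.882 M |  | 40 h |

| run | time / h | L / % | G / % |
|---|---|---|---|
| autumn | 2.50 | 3.5 | 12.9 |
| autumn | 6.00 | 9.3 | 18.9 |
| autumn | 15.0 | 9.8 | 21.8 |
| autumn | 30.0 | 12.4 | 22.0 |
| dusk | 4.00 | 53.6 | 7.3 |
| dusk | 12.0 | 84.8 | 6.9 |
| dusk | 20.0 | 88.8 | 5.8 |
| dusk | 30.0 | 88.9 | 2.2 |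

(scatter of a reading: 1 percentage point)

* share of L in L plus G at 20 min
* share of L in L plus G at 4.0 h
* share of L in L plus G at 40 h
* which of L and G there is more of at 40 h

- the numbers in the tables scatter with a standard deviation of 1 percentage point
- a reading or a percentage of G counts all its forms, free or not

At their last readings, G + 2L, in percent of the X charged, stands at 46.8% in autumn against a J charge of 44.9%, and at 180% in dusk against 184%, so I take one J per G and two per L. If J is used up, then L equal to G is the symmetric case and the zero of my scale, and in this flask that level is 30.0%. I call it the even mark e, a third of the J charged per X charged, and L above e means that L leads.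

My first doubt is whether the flask reaches the balance in time, but those readings come from 30.0 h, earlier than the asked time, so I accept it. The harder doubt is where L stands against e. The ratio m = L/e reads 0.829 in autumn and 1.45 in dusk. A straight line in the J charge gives the flask 1.03, which puts L at 30.9%, 0.90 percentage points from e against a scatter of 1 point in a reading, so that estimate proves nothing. A line in ln J has as good a claim and gives 1.14, or L at 34.1%. I commit to L ahead, and with G taken from the balance, the share of L in L plus G at 40 h comes out between 52.4% and 61.0%. At 4.0 h I expect a share between autumn's 33.0% at 6.00 h and dusk's 88.0% at 4.00 h. The time 20 min comes earlier than any reading, and I give no figure for it.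

The forecast gives 12%, 53% and 68% with L ahead, its end share above my range, and its ground reads: “The ratio of second-step to first-step rate constants, s, rises with J”.

The flask gives shares of 20.3%, 61.1% and 64.3% at the asked times, with L at 34.9% and G at 19.4% at 40 h, so L stands above e and the end share lies 3.3 points above my upper figure.

    X + E ⇌ E + Z (K = 0.673, k = 2.49 M⁻¹ min⁻¹)
    E + Z ⇌ Q (K = 43.0 M⁻¹, k = 7.07 M⁻¹ min⁻¹)
    J + Q ⇌ E + G (K = 2.00, k = 1.16 M⁻¹ min⁻¹)
    J + E + G → E + L (k = 11.5 M⁻² min⁻¹)
    D ⇌ G, rate k5*(cs5 - [G]) while solid is left; crystals form when [G] > cs5 (solubility = 0.160 M, k = 1.63 min⁻¹)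

In the flask at 40 h, E + Z ⇌ Q relaxes, by that step alone and both ways together, with a half-life of 0.481 min, far shorter than the 3.36 h reckoned in the same way for X + E ⇌ E + Z, which is itself shorter than the run. There J, the limiting reagent, stands at 0.966% of its charge, with X at 26.9%, Z at 18.4%, and Q, the resting state, at 88.7% of the catalyst.

In the neighbour charged with 0.53 M of J, e is 18.0% and the ln J line gives m = 0.911, so L at 16.4% falls short of e and G should lead. That neighbour gives L 15.6% and G 22.1% at 40 h, a share of 41.4%.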